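**Retrosynthetic overview**

- Target 23 is a 17-membered macrocycle of four benzene rings: ring A (para-phenylene), ring B (bridge carbon, ether oxygen and OH on three adjacent carbons), ring C (3-aryloxy-4,5-dihydroxy-1-alkyl) and ring D (ortho-phenylene). They are joined by two diaryl ether oxygens and two CH2CH2 bridges, and there is no stereocentre.
- The strategy rests on the ring D carbon that carries the ether oxygen to ring B: it has no activating group. A temporary nitro group para to that carbon (meta to the ring D bridge carbon) lets the hindered ring B phenoxide oxygen, flanked by OMe and the bridge carbon, displace fluoride and close the macrocycle at the ring B O–ring D C bond.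
- After closure the nitro group is removed (NO2 to NH2 to N2+ to H) and the three methyl ethers are cleaved.
- The open-chain precursor is assembled by SNAr of the ring C phenol on 4-fluorobenzaldehyde (A–O–C ether), a Wittig reaction plus hydrogenation (A–B bridge), and a Wittig reaction with 2-fluoro-5-nitrobenzaldehyde plus diimide reduction (C–D bridge).
- All four arenes are bought; the only ring formed is the 17-membered macrocycle, in step 13.

Key step: step 13

Remark: ring C is brought in as commercial methyl 3-hydroxy-4,5-dimethoxybenzoate so that its benzylic carbon stays distinct from the ring A aldehyde; the target is taken to be conformationally mobile, with no stable atropisomer to control.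

**Route**

Step 1
Reactants: 1 methyl 3-hydroxy-4,5-dimethoxybenzoate; 2 4-fluorobenzaldehyde
Product: 3 methyl 3-(4-formylphenoxy)-4,5-dimethoxybenzoate
Conditions: K2CO3, DMF, 120 °C
Reagents that add atoms: none
Why: SNAr diaryl ether synthesis, in which the para formyl group stabilises the Meisenheimer adduct of the phenoxide of 1 on 2 and dry carbonate leaves the methyl ester untouched.

Step 2
Reactants: 3 methyl 3-(4-formylphenoxy)-4,5-dimethoxybenzoate
Product: 4 methyl 3-[4-(hydroxymethyl)phenoxy]-4,5-dimethoxybenzoate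
Conditions: NaBH4, MeOH/THF, 0 °C
Reagents that add atoms: none
Why: Chemoselective borohydride reduction, since NaBH4 at 0 °C reduces the aryl aldehyde but not the methyl benzoate.

Step 3
Reactants: 4 methyl 3-[4-(hydroxymethyl)phenoxy]-4,5-dimethoxybenzoate
Product: 5 {4-[2,3-dimethoxy-5-(methoxycarbonyl)phenoxy]benzyl}triphenylphosphonium bromide
Conditions: PPh3·HBr, MeCN, reflux
Reagents that add atoms: triphenylphosphine hydrobromide, Br.c1ccc(cc1)P(c1ccccc1)c1ccccc1
Why: Direct phosphonium salt formation from a benzylic alcohol, in which the para-aryloxy group assists ionisation of the protonated alcohol and PPh3 captures the benzylic cation, while ester and ethers tolerate the mild acid.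

Step 4
Reactants: 6 o-vanillin (2-hydroxy-3-methoxybenzaldehyde)
Product: 7 3-methoxy-2-(methoxymethoxy)benzaldehyde
Conditions: MOMCl, i-Pr2NEt, CH2Cl2, 0 °C to rt
Reagents that add atoms: chloromethyl methyl ether, COCCl
Why: O-alkylation of the phenol (MOM protection) gives an acetal that withstands the later bases, hydrides, hydrogenation and diimide and is removable with acid without touching nitro, fluoride or methyl ethers.

Step 5
Reactants: 5 {4-[2,3-dimethoxy-5-(methoxycarbonyl)phenoxy]benzyl}triphenylphosphonium bromide; 7 3-methoxy-2-(methoxymethoxy)benzaldehyde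
Product: 9 methyl 3,4-dimethoxy-5-(4-{2-[3-methoxy-2-(methoxymethoxy)phenyl]ethenyl}phenoxy)benzoate as an E/Z mixture, via ring A benzylidene ylide 8 (not isolated)
Conditions: K2CO3, 18-crown-6 (cat.), CH2Cl2, reflux
Reagents that add atoms: none
Why: Wittig olefination of a semi-stabilised benzylic ylide under solid–liquid phase-transfer conditions that spare the ester and the MOM ether; the alkene geometry does not matter because the next step saturates it.

Step 6
Reactants: 9 stilbene ester (E/Z mixture)
Product: 10 methyl 3,4-dimethoxy-5-(4-{2-[3-methoxy-2-(methoxymethoxy)phenyl]ethyl}phenoxy)benzoate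
Conditions: H2 (1 atm), Pd/C, EtOAc, rt
Reagents that add atoms: none
Why: Heterogeneous catalytic hydrogenation saturates both stilbene isomers to one bibenzyl, and the MOM ether, ester and diaryl ether are inert in neutral EtOAc.

Step 7
Reactants: 10 bibenzyl ester
Product: 11 [3,4-dimethoxy-5-(4-{2-[3-methoxy-2-(methoxymethoxy)phenyl]ethyl}phenoxy)phenyl]methanol
Conditions: LiAlH4, THF, 0 °C
Reagents that add atoms: none
Why: Hydride reduction of the methyl ester to the benzylic alcohol, with no other reducible group present.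

Step 8
Reactants: 11 ring C benzylic alcohol
Product: 12 5-(bromomethyl)-1,2-dimethoxy-3-(4-{2-[3-methoxy-2-(methoxymethoxy)phenyl]ethyl}phenoxy)benzene
Conditions: CBr4, PPh3, CH2Cl2, 0 °C
Reagents that add atoms: tetrabromomethane, BrC(Br)(Br)Br
Why: Appel bromination proceeds through an alkoxyphosphonium ion under essentially neutral conditions, which the acid-labile MOM ether tolerates.

Step 9
Reactants: 12 ring C benzylic bromide
Product: 13 [3,4-dimethoxy-5-(4-{2-[3-methoxy-2-(methoxymethoxy)phenyl]ethyl}phenoxy)benzyl]triphenylphosphonium bromide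
Conditions: PPh3, toluene, 100 °C
Reagents that add atoms: triphenylphosphine, c1ccc(cc1)P(c1ccccc1)c1ccccc1
Why: SN2 quaternisation of PPh3 by the reactive benzylic bromide, with the salt expected to precipitate from toluene.

Step 10
Reactants: 13 ring C phosphonium bromide; 14 2-fluoro-5-nitrobenzaldehyde
Product: 16 1-fluoro-2-{2-[3,4-dimethoxy-5-(4-{2-[3-methoxy-2-(methoxymethoxy)phenyl]ethyl}phenoxy)phenyl]ethenyl}-4-nitrobenzene as an E/Z mixture, via ring C benzylidene ylide 15 (not isolated)
Conditions: NaN(SiMe3)2, THF, 0 °C; then 14, −78 °C to rt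
Reagents that add atoms: none
Why: Wittig olefination with a pre-formed ylide, so that no free base meets the activated fluoride; the ylide carbon adds to the very electrophilic aldehyde at low temperature, and the MOM group keeps the ring B oxygen from attacking the C–F bond.

Step 11
Reactants: 16 nitrostilbene (E/Z mixture)
Product: 17 1-fluoro-2-{2-[3,4-dimethoxy-5-(4-{2-[3-methoxy-2-(methoxymethoxy)phenyl]ethyl}phenoxy)phenyl]ethyl}-4-nitrobenzene
Conditions: TsNHNH2 (excess), NaOAc, DME/H2O, reflux
Reagents that add atoms: none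
Why: Diimide reduction, in which HN=NH generated from the sulfonyl hydrazide transfers H2 to the nonpolar C=C in a concerted syn fashion and leaves the nitro group and the C–F bond alone, which H2 over Pd/C would not.

Step 12
Reactants: 17 MOM-protected open-chain fluoronitroarene
Product: 18 2-[2-(4-{5-[2-(2-fluoro-5-nitrophenyl)ethyl]-2,3-dimethoxyphenoxy}phenyl)ethyl]-6-methoxyphenol
Conditions: conc. HCl (cat.), MeOH/THF, 50 °C
Reagents that add atoms: none
Why: Acid-catalysed acetal methanolysis removes the MOM group; methyl ethers, nitro group and aryl fluoride are inert to dilute acid and no nucleophile for SNAr is present.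

Step 13
Reactants: 18 open-chain fluoronitroarene phenol
Product: 19 nitro tri-O-methyl macrocycle (17-membered ring; nitro on ring D para to the new ether oxygen)
Conditions: Cs2CO3, DMF, 80 °C, slow addition of 18, final 0.002 M
Reagents that add atoms: none
Why: Cs2CO3 deprotonates the ring B phenol, and the phenoxide oxygen adds to the fluorine-bearing carbon of ring D to give a Meisenheimer complex whose charge is delocalised into the para nitro group, after which fluoride leaves (addition–elimination SNAr). The closest known reaction type is the intramolecular SNAr cycloetherification of nitro-activated aryl fluorides to macrocyclic diaryl ethers. The 17-membered ring closes by end-to-end O-arylation, the oxygen at one chain terminus attacking the aromatic carbon at the other, so the new bond is ring B O–ring D C. No stereocentre is formed. The step needs ring closure to outrun oligomerisation and needs a single reacting site: slow addition into dilute base keeps the phenoxide concentration low, 18 has only one phenol and one activated C–F, and the ring D benzylic CH2 is meta to the nitro group and therefore not acidified. The 2,6-disubstituted phenoxide and the ortho-alkylated electrophile, which hamper copper-mediated couplings, should be tolerated because the nitro group and the small fluoride leaving group drive the addition.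

Step 14
Reactants: 19 nitro tri-O-methyl macrocycle
Product: 20 amino tri-O-methyl macrocycle (NH2 in place of NO2 on ring D)
Conditions: H2 (1 atm), Pd/C, EtOAc/MeOH, rt
Reagents that add atoms: none
Why: Catalytic hydrogenation of an aromatic nitro group to the aniline, with the diaryl and methyl ethers unaffected.

Step 15
Reactants: 20 amino tri-O-methyl macrocycle
Product: 22 tri-O-methyl macrocycle (ring D unsubstituted apart from its ether oxygen and bridge carbon), via ring D diazonium chloride 21 (not isolated)
Conditions: NaNO2, aq. HCl, THF, 0 °C; then H3PO2, Cu2O (cat.), 0 °C to rt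
Reagents that add atoms: none
Why: Diazotisation followed by hypophosphorous acid reduction (reductive deamination), in which the aryl radical formed on loss of N2 abstracts hydrogen from H3PO2.

Step 16
Reactants: 22 tri-O-methyl macrocycle
Product: 23 CNP0290892.0 (target triol)
Conditions: BBr3, CH2Cl2, −78 °C to rt
Reagents that add atoms: none
Why: Lewis acid cleavage of aryl methyl ethers (boron complexation, then bromide attack on methyl) frees the three phenols, and diaryl ether bonds resist BBr3.

**Compound list**

1 | methyl 3-hydroxy-4,5-dimethoxybenzoate | COC(=O)c1cc(O)c(OC)c(OC)c1 | starting material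
2 | 4-fluorobenzaldehyde | O=Cc1ccc(F)cc1 | starting material
3 | methyl 3-(4-formylphenoxy)-4,5-dimethoxybenzoate | COC(=O)c1cc(OC)c(OC)c(Oc2ccc(C=O)cc2)c1 | intermediate
4 | methyl 3-[4-(hydroxymethyl)phenoxy]-4,5-dimethoxybenzoate | COC(=O)c1cc(OC)c(OC)c(Oc2ccc(CO)cc2)c1 | intermediate
5 | {4-[2,3-dimethoxy-5-(methoxycarbonyl)phenoxy]benzyl}triphenylphosphonium bromide | COC(=O)c1cc(OC)c(OC)c(Oc2ccc(C[P+](c3ccccc3)(c3ccccc3)c3ccccc3)cc2)c1.[Br-] | intermediate
6 | o-vanillin (2-hydroxy-3-methoxybenzaldehyde) | COc1cccc(C=O)c1O | starting material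
7 | 3-methoxy-2-(methoxymethoxy)benzaldehyde | COCOc1c(OC)cccc1C=O | intermediate
8 | ring A benzylidene ylide (ylide of 5) | COC(=O)c1cc(OC)c(OC)c(Oc2ccc(C=P(c3ccccc3)(c3ccccc3)c3ccccc3)cc2)c1 | intermediate (not isolated)
9 | methyl 3,4-dimethoxy-5-(4-{2-[3-methoxy-2-(methoxymethoxy)phenyl]ethenyl}phenoxy)benzoate, E/Z mixture (geometry unspecified) | COCOc1c(OC)cccc1C=Cc1ccc(Oc2cc(cc(OC)c2OC)C(=O)OC)cc1 | intermediate
10 | methyl 3,4-dimethoxy-5-(4-{2-[3-methoxy-2-(methoxymethoxy)phenyl]ethyl}phenoxy)benzoate | COCOc1c(OC)cccc1CCc1ccc(Oc2cc(cc(OC)c2OC)C(=O)OC)cc1 | intermediate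
11 | [3,4-dimethoxy-5-(4-{2-[3-methoxy-2-(methoxymethoxy)phenyl]ethyl}phenoxy)phenyl]methanol | COCOc1c(OC)cccc1CCc1ccc(Oc2cc(CO)cc(OC)c2OC)cc1 | intermediate
12 | 5-(bromomethyl)-1,2-dimethoxy-3-(4-{2-[3-methoxy-2-(methoxymethoxy)phenyl]ethyl}phenoxy)benzene | COCOc1c(OC)cccc1CCc1ccc(Oc2cc(CBr)cc(OC)c2OC)cc1 | intermediate
13 | [3,4-dimethoxy-5-(4-{2-[3-methoxy-2-(methoxymethoxy)phenyl]ethyl}phenoxy)benzyl]triphenylphosphonium bromide | COCOc1c(OC)cccc1CCc1ccc(Oc2cc(C[P+](c3ccccc3)(c3ccccc3)c3ccccc3)cc(OC)c2OC)cc1.[Br-] | intermediate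
14 | 2-fluoro-5-nitrobenzaldehyde | O=Cc1cc(ccc1F)[N+](=O)[O-] | starting material
15 | ring C benzylidene ylide (ylide of 13) | COCOc1c(OC)cccc1CCc1ccc(Oc2cc(C=P(c3ccccc3)(c3ccccc3)c3ccccc3)cc(OC)c2OC)cc1 | intermediate (not isolated)
16 | 1-fluoro-2-{2-[3,4-dimethoxy-5-(4-{2-[3-methoxy-2-(methoxymethoxy)phenyl]ethyl}phenoxy)phenyl]ethenyl}-4-nitrobenzene, E/Z mixture (geometry unspecified) | COCOc1c(OC)cccc1CCc1ccc(Oc2cc(C=Cc3cc(ccc3F)[N+](=O)[O-])cc(OC)c2OC)cc1 | intermediate
17 | 1-fluoro-2-{2-[3,4-dimethoxy-5-(4-{2-[3-methoxy-2-(methoxymethoxy)phenyl]ethyl}phenoxy)phenyl]ethyl}-4-nitrobenzene | COCOc1c(OC)cccc1CCc1ccc(Oc2cc(CCc3cc(ccc3F)[N+](=O)[O-])cc(OC)c2OC)cc1 | intermediate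
18 | 2-[2-(4-{5-[2-(2-fluoro-5-nitrophenyl)ethyl]-2,3-dimethoxyphenoxy}phenyl)ethyl]-6-methoxyphenol | COc1cc(CCc2cc(ccc2F)[N+](=O)[O-])cc(Oc2ccc(CCc3cccc(OC)c3O)cc2)c1OC | intermediate
19 | nitro tri-O-methyl macrocycle (nitro on ring D para to the ring B–O–ring D oxygen) | COc1cc2cc(c1OC)Oc1ccc(cc1)CCc1cccc(OC)c1Oc1ccc(cc1CC2)[N+](=O)[O-] | intermediate
20 | amino tri-O-methyl macrocycle | COc1cc2cc(c1OC)Oc1ccc(cc1)CCc1cccc(OC)c1Oc1ccc(N)cc1CC2 | intermediate
21 | ring D diazonium chloride of the tri-O-methyl macrocycle | COc1cc2cc(c1OC)Oc1ccc(cc1)CCc1cccc(OC)c1Oc1ccc(cc1CC2)[N+]#N.[Cl-] | intermediate (not isolated)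
22 | tri-O-methyl macrocycle | COc1cc2cc(c1OC)Oc1ccc(cc1)CCc1cccc(OC)c1Oc1ccccc1CC2 | intermediate
23 | CNP0290892.0 | Oc1cc2cc(c1O)Oc1ccc(cc1)CCc1cccc(O)c1Oc1ccccc1CC2 | target

**Step count**

Total: 16 steps. Longest linear sequence: 15 steps (steps 1–3 and 5–16, from 1 and 2); step 4 is a one-step side branch.

**Steps most likely to fail, with fallbacks**

1. Step 13 (macrocyclisation). Intermolecular etherification to dimers and oligomers may outpace closure of the 17-membered ring, because the closing bond joins two ortho-substituted arenes and the phenoxide is sterically shielded.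
   Fallback: make the hindered ether intermolecularly on a doubly activated fluoride and close the ring at the C–D bridge by an intramolecular Wittig reaction instead. It sets out from 10 and returns at 20.
   - Methanolic HCl removes the MOM group of 10 to give methyl 3-{4-[2-(2-hydroxy-3-methoxyphenyl)ethyl]phenoxy}-4,5-dimethoxybenzoate F1.
   - LiAlH4 reduces the ester to 2-(2-{4-[5-(hydroxymethyl)-2,3-dimethoxyphenoxy]phenyl}ethyl)-6-methoxyphenol F2.
   - The phenoxide of F2 (K2CO3, DMF, rt) displaces the fluoride of 14, which is activated by both the ortho formyl and the para nitro group, giving 2-[2-(2-{4-[5-(hydroxymethyl)-2,3-dimethoxyphenoxy]phenyl}ethyl)-6-methoxyphenoxy]-5-nitrobenzaldehyde F3.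
   - PPh3·HBr in MeCN converts the benzylic alcohol into the ring C phosphonium bromide aldehyde F4.
   - Slow addition of F4 to K2CO3 and 18-crown-6 in CH2Cl2 at high dilution forms the ring C ylide aldehyde F5, which is not isolated and closes to the macrocyclic nitrostilbene F6.
   - H2 over Pd/C saturates the alkene and reduces the nitro group in one operation, giving 20.

2. Step 11 (diimide reduction). Saturation of the stilbene may stall, and during the long reflux the sulfinate and hydrazide nucleophiles may slowly displace the activated fluoride.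
   Fallback: build the C–D bridge by a B-alkyl Suzuki–Miyaura coupling, so that no alkene has to be reduced beside the nitro group. It sets out from 11 and returns at 17, bypassing steps 8–11.
   - MnO2 in CH2Cl2 oxidises 11 to 3,4-dimethoxy-5-(4-{2-[3-methoxy-2-(methoxymethoxy)phenyl]ethyl}phenoxy)benzaldehyde F7.
   - Ph3P=CH2 in THF gives the ring C styrene F8.
   - 9-BBN in THF hydroborates the vinyl group at its terminal carbon to the B-alkyl-9-BBN F9, which is not isolated.
   - F9 is coupled with commercial 2-bromo-1-fluoro-4-nitrobenzene (Fc1ccc(cc1Br)[N+](=O)[O-]) using PdCl2(dppf), K3PO4, DMF/THF/H2O, 50 °C, giving 17.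

3. Step 15 (reductive deamination). The diazonium ion may be diverted into azo coupling with the electron-rich ring C or into hydrolysis to a phenol before hydrogen transfer takes place.
   Fallback: skip the amine and diazonium altogether and remove the nitro group of 19 directly by palladium-catalysed reductive denitration (Pd(acac)2, BrettPhos, K3PO4, 2-propanol, 1,4-dioxane, 130 °C). Zerovalent palladium inserts into the Ar–NO2 bond, the isopropoxide supplies hydride, and reductive elimination gives the arene. It sets out from 19 and returns at 22, replacing steps 14 and 15; no new compound is made (F0).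

**Further compounds**

F1 | step 13 | methyl 3-{4-[2-(2-hydroxy-3-methoxyphenyl)ethyl]phenoxy}-4,5-dimethoxybenzoate | COC(=O)c1cc(OC)c(OC)c(Oc2ccc(CCc3cccc(OC)c3O)cc2)c1
F2 | step 13 | 2-(2-{4-[5-(hydroxymethyl)-2,3-dimethoxyphenoxy]phenyl}ethyl)-6-methoxyphenol | COc1cccc(CCc2ccc(Oc3cc(CO)cc(OC)c3OC)cc2)c1O
F3 | step 13 | 2-[2-(2-{4-[5-(hydroxymethyl)-2,3-dimethoxyphenoxy]phenyl}ethyl)-6-methoxyphenoxy]-5-nitrobenzaldehyde | COc1cccc(CCc2ccc(Oc3cc(CO)cc(OC)c3OC)cc2)c1Oc1ccc(cc1C=O)[N+](=O)[O-]
F4 | step 13 | ring C phosphonium bromide aldehyde | COc1cccc(CCc2ccc(Oc3cc(C[P+](c4ccccc4)(c4ccccc4)c4ccccc4)cc(OC)c3OC)cc2)c1Oc1ccc(cc1C=O)[N+](=O)[O-].[Br-]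
F5 | step 13 | ring C ylide aldehyde (not isolated) | COc1cccc(CCc2ccc(Oc3cc(C=P(c4ccccc4)(c4ccccc4)c4ccccc4)cc(OC)c3OC)cc2)c1Oc1ccc(cc1C=O)[N+](=O)[O-]
F6 | step 13 | macrocyclic nitrostilbene (alkene geometry unspecified) | COc1cc2cc(c1OC)Oc1ccc(cc1)CCc1cccc(OC)c1Oc1ccc(cc1C=C2)[N+](=O)[O-]
F7 | step 11 | 3,4-dimethoxy-5-(4-{2-[3-methoxy-2-(methoxymethoxy)phenyl]ethyl}phenoxy)benzaldehyde | COCOc1c(OC)cccc1CCc1ccc(Oc2cc(C=O)cc(OC)c2OC)cc1
F8 | step 11 | ring C styrene (5-ethenyl-1,2-dimethoxy-3-(4-{2-[3-methoxy-2-(methoxymethoxy)phenyl]ethyl}phenoxy)benzene) | COCOc1c(OC)cccc1CCc1ccc(Oc2cc(C=C)cc(OC)c2OC)cc1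
F9 | step 11 | B-alkyl-9-BBN from F8 (not isolated) | COCOc1c(OC)cccc1CCc1ccc(Oc2cc(CCB3C4CCCC3CCC4)cc(OC)c2OC)cc1
F0 | step 15 | none | none
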